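The rate constants were set for the occasion; the result is computed.

The Q left over in a flask is where this reckoning for D starts.

    D + Q ⇌ L + E (K1 = 1.3, k1 = 4.21 × 10⁻⁵ M⁻¹ s⁻¹)
    Z + Q ⇌ L + D (K2 = 0.132, k2 = 4.84 × 10⁻⁴ M⁻¹ s⁻¹)
    J + Q ⇌ L + Z (K3 = 0.65, k3 = 4.19 × 10⁻⁴ M⁻¹ s⁻¹)

all flasks: Q 0.0638 M

| run | J | time | remark |
|---|---|---|---|
| east | 0.058 M (fed, over 8.00 h) | 8.0 h | a stirred flask in which J is dosed at a steady rate over 8.00 h without added volume, worked up at 8.0 h |
| west | 0.058 M |  | a single well-mixed tank run continuously and read at steady state, 8.0 h in it on average |
| south-east | 0.058 M |  | one stirred flow tank at steady state, fed with the mixture as stated, mean residence time 24.0 h |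
| north-west | 0.058 M | 8.0 h | a closed flask charged with all of it at once and left for 8.0 h |

1. the set-up with the highest amount of D at the outlet or at the end, in percent of the J put in ("none" if the first two lie within 2 percentage points) (east / west / south-east / north-west / none)
2. amount of D at the outlet or at the end, in percent of the J put in, east
3. amount of D at the outlet or at the end, in percent of the J put in, west
4. amount of D at the outlet or at the end, in percent of the J put in, south-east
5. amount of D at the outlet or at the end, in percent of the J put in, north-west

- the stated concentrations are those of everything mixed, before any reaction; amounts are the same in each set-up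
- the feed brings no volume worth counting
- run time (east): 8.0 h

**Times first.** In north-west, taken as pseudo-first-order at the charges, forward rates alone, J has a half-life of 7.2 h by the step J + Q, and Z one of 6.2 h by the step Z + Q. There D has 72 h by the step D + Q, longer than the time 8.0 h, so the reckoning drops E.

**Upper bound.** While the step Z + Q runs forward, D stays below its balance value, 0.132 times Q times Z over L, in fractions of the J charge. Z over L stays below one, and Q stays below its charge. That gives the Q cap, 0.132 times the charged Q over the charged J: 14.5%.

**Tightening.** If the step J + Q comes to balance with L equal to Z, Z reaches 46.8%, and the Q left lowers the cap to 8.35%. Each Z brings one L and each D brings two, and counting that gives 6.53%, a top estimate for that state and not a strict bound.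

**Rough floor.** For the dosed east flask, a reckoning with the forward step J + Q at charged Q puts the J turned over at 30.3%. Scaling the top estimate by that share gives 1.97%, an estimate too.

**The forecast.** It gives 4.2% for east, 4.7% for west, 5.5% for south-east and 5.7% for north-west, between these two estimates. Its call is none, with the top two “come out nearly level at the top”.

**The result.** The flasks give 4.20%, 4.69%, 5.39% and 5.73% in that order, and the call is none: the top two stand 0.34 percentage points apart against a margin of 2 points.

**Neighbour flask.** In north-west at 8.00 h, the cap times the share of Q left times Z over L reads 6.35%, above its D. The east answer has moved by 5 points at 0.119 M of Q, all other amounts and the time held. The neighbour, east with 0.26 M of Q, has a cap of 59.2%. At 8.00 h it holds 81.4% of its Q and 38.3% Z with 0.0485 M L, so the same product reads 22.1%, and D stands below it at 19.0%.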